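- The trap in the gamma flask is to take its highest reading, 75.7% at 5.00 h, for the peak itself.

- gamma: starting material 0.50 M; partner 0.60 M; the very flask that is asked about, followed so far
- flask: starting material 0.50 M; partner 0.600 M; time 20 h

gamma run (percent of the starting material charged)

| time / h | target / % |
|---|---|
| 1.00 | 60.3 |
| 1.50 | 68.0 |
| 2.50 | 74.4 |
| 5.00 | 75.7 |
| 8.00 | 70.2 |

(standard deviation of a reading: 0.3 percentage points)



- time up to 20 h at which target stands highest
- the amount of target, in percent of the starting material charged, at that time
- the first time at which target reaches 23%, in the same percent

- I reckon with two times. Starting material is the limiting reagent.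
- Extreme one is the gamma flask with fill and no loss, second order in [starting material] and [partner]. The first reading then gives the fill time, the inverse of k[partner] at the charge: 0.739 h.
- That extreme puts 23% at 0.215 h.
- Extreme two is the gamma flask with fill finished and target simply fading. The fade time, the time in which target shrinks by a factor e across the two latest readings, is 39.8 h.
- The fade line, carried back to 2.50 h, gives 80.6%. I take that as my ceiling, since fill was still adding then.
- The fill time is far shorter than the fade time, so the gamma flask should peak high. I commit to a peak between 75.7% and 80.6%, somewhere from 2.50 h to 8.00 h.
- The forecast gives 76.8% at 3.7 h and 23% at 0.21 h, saying “Formation falls to match loss” at the peak; its peak lies inside my bracket, and its first time is close to my 0.215 h.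
- The flask gives 76.6% at 3.70 h, and 23% at 0.204 h.

    starting material + partner ⇌ target + released group (K = 29.0, k = 2.40 M⁻¹ h⁻¹)
    released group → by-product carried off (k = 0.200 h⁻¹)
    target ⇌ isomer of the product (K = 2.57, k = 0.0471 h⁻¹)

- At 20.0 h target is made at 0.0907 of the rate at which it is used up, so the late flask runs close to extreme two. The fade time carries 76.6% at 3.70 h to 50.9% at 20 h, and the flask stands at 49.8%. Read on to 30 h, the same flask is reckoned from 49.8% to 38.7%, and it holds 39.7%.

(Readings and results are simulated with made-up constants, and the scatter is random.)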